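Ring B of the spiro[5.5]undecadienedione is cut at the bond between the spiro carbon C6 and the isopropyl-bearing C11 and at the C8=C9 olefin. C6 lies between the two carbonyls of ring A, so the free methylene of a ring A dione can act twice as a carbon nucleophile. In one flask it first adds to (E)-4-methylpent-2-enal under amine catalysis (C6–C11, sets C11); its enolate then adds to a 1-substituted vinylphosphonium salt and the ylide olefinates the pendant aldehyde (C6–C7 and C8=C9). The precursors are only the dione, the enal and the phosphonium salt, and the homoprenyl group is placed on C8 without ambiguity.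

Key step: step 6

Remark: the target is numbered as a spiro[5.5]undecane (ring A = dione ring C1–C6, ring B = cyclohexene ring C6–C11); enolisable 1,3-dicarbonyl compounds are written in one tautomeric form, and 12 is written as the open aldehyde although it should rest as its cyclic hemiacetals.

Step 1
Reactants: 1 tert-butyl 3-oxopentanoate; 2 dimethyl 2,2-dimethylpropanedioate
Product: 4 tert-butyl 2,4-dihydroxy-3,5,5-trimethyl-6-oxocyclohexa-1,3-diene-1-carboxylate, via acyclic diketo diester 3 (not isolated)
Conditions: NaH, THF, 0 °C; n-BuLi, −10 °C; then 2, −78 °C → rt, then 60 °C; aq. HCl work-up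
Reagents that add atoms: none
Why: The γ-carbon of the β-keto ester dianion acylates one ester group of 2 (Claisen condensation of a 1,3-dicarbonyl dianion) and the methoxide set free drives Dieckmann closure of the α-carbon onto the second ester, the doubly enolised cyclic β-triketone ester being the thermodynamic sink over any O-acylated enol lactone.

Step 2
Reactants: 4
Product: 5 tert-butyl 2-hydroxy-4-methoxy-3,5,5-trimethyl-6-oxocyclohexa-1,3-diene-1-carboxylate
Conditions: TMSCHN2 (1.05 equiv), toluene/MeOH (4:1), 0 °C
Reagents that add atoms: (trimethylsilyl)diazomethane, C[Si](C)(C)C=[N+]=[N-]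
Why: Diazoalkane O-methylation of an enolic β-triketone should take place at the C4 hydroxyl, the only one not held in the hydrogen-bonded chelate with the ester carbonyl, as in the methylation of acylphloroglucinol-derived triketones.

Step 3
Reactants: 5
Product: 7 5-methoxy-4,6,6-trimethylcyclohex-4-ene-1,3-dione, via β-keto acid 6 (not isolated)
Conditions: CF3CO2H/CH2Cl2 (1:4), 0 °C → rt; then toluene, 60 °C
Reagents that add atoms: none
Why: Acidolysis of the tert-butyl ester gives the chelated β-keto acid 6, which should lose CO2 on gentle warming (β-keto acid decarboxylation), while the vinylogous methyl ester is not hydrolysed in the absence of water.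

Step 4
Reactants: 8 6-methylhept-5-en-2-one
Product: 9 6-methylhepta-1,5-dien-2-yl trifluoromethanesulfonate
Conditions: LiN(i-Pr)2, THF, −78 °C; then PhNTf2, −78 → 0 °C; aq. NH4Cl work-up
Reagents that add atoms: N-phenylbis(trifluoromethanesulfonimide), O=S(=O)(N(c1ccccc1)S(=O)(=O)C(F)(F)F)C(F)(F)F
Why: Kinetic deprotonation of the methyl ketone at the methyl group and O-sulfonylation of the less substituted lithium enolate (enol triflate formation) should give the 1,1-disubstituted vinyl triflate.

Step 5
Reactants: 9
Product: 10 (6-methylhepta-1,5-dien-2-yl)triphenylphosphonium trifluoromethanesulfonate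
Conditions: PPh3 (1.05 equiv), Pd(PPh3)4 (3 mol%), THF, 65 °C
Reagents that add atoms: triphenylphosphine, c1ccc(cc1)P(c1ccccc1)c1ccccc1
Why: Oxidative addition of the vinyl triflate to zerovalent palladium followed by P–C reductive elimination is a known palladium-catalysed route from vinyl triflates and PPh3 to vinylphosphonium triflates, and the trisubstituted olefin is a spectator.

Step 6
Reactants: 7; 11 (E)-4-methylpent-2-enal; 10
Product: 14 (6R,11S)-3-methoxy-2,4,4-trimethyl-8-(4-methylpent-3-en-1-yl)-11-(propan-2-yl)spiro[5.5]undeca-2,8-diene-1,5-dione, via Michael aldehyde 12 (not isolated), via phosphorus ylide 13 (not isolated)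
Conditions: 11 (1.2 equiv), (S)-α,α-diphenylprolinol trimethylsilyl ether (15 mol%), PhCO2H (15 mol%), toluene, 0 °C → rt; concentrate; THF, NaN(SiMe3)2 (1.2 equiv), 0 °C; then 10 (1.3 equiv), 0 → 55 °C
Reagents that add atoms: none
Why: The enol of 7 adds to the iminium ion of 11 (organocatalytic Michael addition of a cyclic 1,3-dione to an enal) to give 12; its sodium enolate then attacks the CH2 terminus of 10 through carbon, and the non-stabilised ylide 13 closes on the aldehyde with loss of Ph3PO (Schweizer-type cycloalkene synthesis: conjugate addition to a vinylphosphonium salt, then intramolecular Wittig olefination). Ring B closes in the olefination by 6-exo attack of the ylide carbon on the aldehyde and oxaphosphetane collapse, which can only give the ring-cis olefin C8=C9 with the homoprenyl group on C8; no other ring is formed. C11 is set by the catalyst: the diphenyl(silyloxy)methyl group shields one face of the E-configured s-trans iminium ion, and attack of the dione carbon on the open face should give the S configuration. C6 is set in the quaternisation by substrate control: the enolate should be alkylated anti to the isopropyl group in the conformer that keeps the aldehyde arm beside the vinylogous-ester oxygen (assumed to be the more basic one, through which the lactol forms and the sodium ion bridges), which places the isopropyl group cis to the C1 carbonyl as required; this is the least secure element of the step. The step needs C- over O-attack on 10 and olefination faster than retro-Michael loss of the aldehyde arm: O-adducts cannot olefinate productively and revert, the carbon adduct is drained irreversibly by the six-ring Wittig closure, and after enolate formation no proton acidic enough to quench the ylide durably is left.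

Compound list
1 | tert-butyl 3-oxopentanoate | CCC(=O)CC(=O)OC(C)(C)C | starting material
2 | dimethyl 2,2-dimethylpropanedioate | COC(=O)C(C)(C)C(=O)OC | starting material
3 | 7-tert-butyl 1-methyl 2,2,4-trimethyl-3,5-dioxoheptanedioate | COC(=O)C(C)(C)C(=O)C(C)C(=O)CC(=O)OC(C)(C)C | intermediate
4 | tert-butyl 2,4-dihydroxy-3,5,5-trimethyl-6-oxocyclohexa-1,3-diene-1-carboxylate | O=C1C(C)(C)C(O)=C(C)C(O)=C1C(=O)OC(C)(C)C | intermediate
5 | tert-butyl 2-hydroxy-4-methoxy-3,5,5-trimethyl-6-oxocyclohexa-1,3-diene-1-carboxylate | O=C1C(C)(C)C(OC)=C(C)C(O)=C1C(=O)OC(C)(C)C | intermediate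
6 | 2-hydroxy-4-methoxy-3,5,5-trimethyl-6-oxocyclohexa-1,3-diene-1-carboxylic acid | O=C1C(C)(C)C(OC)=C(C)C(O)=C1C(=O)O | intermediate
7 | 5-methoxy-4,6,6-trimethylcyclohex-4-ene-1,3-dione | COC1=C(C)C(=O)CC(=O)C1(C)C | intermediate
8 | 6-methylhept-5-en-2-one | CC(=O)CCC=C(C)C | starting material
9 | 6-methylhepta-1,5-dien-2-yl trifluoromethanesulfonate | C=C(CCC=C(C)C)OS(=O)(=O)C(F)(F)F | intermediate
10 | (6-methylhepta-1,5-dien-2-yl)triphenylphosphonium trifluoromethanesulfonate | C=C(CCC=C(C)C)[P+](c1ccccc1)(c1ccccc1)c1ccccc1.[O-]S(=O)(=O)C(F)(F)F | intermediate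
11 | (E)-4-methylpent-2-enal | CC(C)/C=C/C=O | starting material
12 | (3S)-3-(4-methoxy-3,5,5-trimethyl-2,6-dioxocyclohex-3-en-1-yl)-4-methylpentanal | O=CC[C@@H](C(C)C)C1C(=O)C(C)=C(OC)C(C)(C)C1=O | intermediate
13 | (3S)-3-[(1R)-4-methoxy-3,5,5-trimethyl-1-[6-methyl-2-(triphenyl-λ5-phosphanylidene)hept-5-en-1-yl]-2,6-dioxocyclohex-3-en-1-yl]-4-methylpentanal | COC1=C(C)C(=O)[C@@](CC(CCC=C(C)C)=P(c2ccccc2)(c2ccccc2)c2ccccc2)([C@@H](CC=O)C(C)C)C(=O)C1(C)C | intermediate
14 | (6R,11S)-3-methoxy-2,4,4-trimethyl-8-(4-methylpent-3-en-1-yl)-11-(propan-2-yl)spiro[5.5]undeca-2,8-diene-1,5-dione | COC1=C(C)C(=O)[C@]2(CC(CCC=C(C)C)=CC[C@H]2C(C)C)C(=O)C1(C)C | target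

Total step count: 6. Longest linear sequence: 4 steps (steps 1, 2, 3 and 6; steps 4 and 5 form the second branch).

Steps most likely to fail

Step 6 (key step). The likely failure is poor facial selectivity when the enolate is quaternised at C6, because the two carbonyl flanks of ring A differ only remotely. The C6 epimer would be a diastereomer and would have to be removed. Quenching of the ylide or retro-Michael loss of the aldehyde arm before olefination are further risks. The fallback sets out from 12 and returns at 14. The Michael addition is run alone and 12 is isolated as its lactols. The dianion of 2-methylprop-2-en-1-ol (n-BuLi, TMEDA) is alkylated with 1-bromo-3-methylbut-2-ene to give 6-methyl-2-methylidenehept-5-en-1-ol F1, which ClCO2Me and pyridine convert into methyl (6-methyl-2-methylidenehept-5-en-1-yl) carbonate F2. Allylation of 12 with F2 under Pd2(dba)3 and a DACH-phenyl Trost ligand (the antipode matched to C11) sets C6 under catalyst control in a Tsuji–Trost quaternisation. It should give (3S)-3-[(1R)-4-methoxy-3,5,5-trimethyl-1-(6-methyl-2-methylidenehept-5-en-1-yl)-2,6-dioxocyclohex-3-en-1-yl]-4-methylpentanal F3. Wittig methylenation of the aldehyde (Ph3P=CH2, THF, 0 °C) gives (6R)-3-methoxy-2,4,4-trimethyl-6-(6-methyl-2-methylidenehept-5-en-1-yl)-6-[(3S)-2-methylhex-5-en-3-yl]cyclohex-2-ene-1,5-dione F4. Ring-closing metathesis with the second-generation Grubbs catalyst RuCl2(=CHPh)(PCy3)(H2IMes) in CH2Cl2 at 40 °C then closes ring B to 14.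

Step 1. The likely failure is ring closure through the enolate oxygen (enol lactone) or sluggish attack of the dianion on the hindered malonate ester. The fallback sets out from 1 and 2 and returns at 4. Mono-saponification of 2 (KOH, 1 equiv, MeOH; then HCl) gives 3-methoxy-2,2-dimethyl-3-oxopropanoic acid F5, and (COCl)2 with catalytic DMF gives methyl 3-chloro-2,2-dimethyl-3-oxopropanoate F6. The magnesium enolate of 1 (MgCl2, Et3N, MeCN, 0 °C) is C-acylated with F6 at its α-carbon to give 1-tert-butyl 5-methyl 4,4-dimethyl-3-oxo-2-propanoylpentanedioate F7. A separate Dieckmann closure of the propanoyl α-carbon onto the methyl ester (LiN(SiMe3)2, 2.2 equiv, THF, −78 °C → rt) then gives 4.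

Step 2. The likely failure is methylation at the chelated hydroxyl next to the ester, or twofold methylation, so that regiocontrol over the enol ether is lost. The fallback sets out from 2 and returns at 5, and installs the methoxy group before ring closure. Crossed Claisen condensation of the lithium enolate of methyl propanoate with 2 gives dimethyl 2,2,4-trimethyl-3-oxopentanedioate F8. Its only enolisable β-keto ester unit is O-methylated (NaH, DMPU, Me2SO4) to dimethyl 3-methoxy-2,2,4-trimethylpent-3-enedioate F9. The lithium enolate of tert-butyl acetate (2.2 equiv, THF, −78 °C → rt) should attack the saturated ester to give 7-tert-butyl 1-methyl 3-methoxy-2,4,4-trimethyl-5-oxohept-2-enedioate F10. F10 is not isolated and should close by Dieckmann condensation onto the conjugated ester to give 5.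

Further compounds
F1 | step 6 | 6-methyl-2-methylidenehept-5-en-1-ol | C=C(CO)CCC=C(C)C
F2 | step 6 | methyl (6-methyl-2-methylidenehept-5-en-1-yl) carbonate | COC(=O)OCC(=C)CCC=C(C)C
F3 | step 6 | (3S)-3-[(1R)-4-methoxy-3,5,5-trimethyl-1-(6-methyl-2-methylidenehept-5-en-1-yl)-2,6-dioxocyclohex-3-en-1-yl]-4-methylpentanal | COC1=C(C)C(=O)[C@@](CC(=C)CCC=C(C)C)([C@@H](CC=O)C(C)C)C(=O)C1(C)C
F4 | step 6 | (6R)-3-methoxy-2,4,4-trimethyl-6-(6-methyl-2-methylidenehept-5-en-1-yl)-6-[(3S)-2-methylhex-5-en-3-yl]cyclohex-2-ene-1,5-dione | COC1=C(C)C(=O)[C@@](CC(=C)CCC=C(C)C)([C@@H](CC=C)C(C)C)C(=O)C1(C)C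
F5 | step 1 | 3-methoxy-2,2-dimethyl-3-oxopropanoic acid | COC(=O)C(C)(C)C(=O)O
F6 | step 1 | methyl 3-chloro-2,2-dimethyl-3-oxopropanoate | COC(=O)C(C)(C)C(Cl)=O
F7 | step 1 | 1-tert-butyl 5-methyl 4,4-dimethyl-3-oxo-2-propanoylpentanedioate | CCC(=O)C(C(=O)OC(C)(C)C)C(=O)C(C)(C)C(=O)OC
F8 | step 2 | dimethyl 2,2,4-trimethyl-3-oxopentanedioate | COC(=O)C(C)C(=O)C(C)(C)C(=O)OC
F9 | step 2 | dimethyl 3-methoxy-2,2,4-trimethylpent-3-enedioate | COC(=O)C(C)=C(OC)C(C)(C)C(=O)OC
F10 | step 2 | 7-tert-butyl 1-methyl 3-methoxy-2,4,4-trimethyl-5-oxohept-2-enedioate | COC(=O)C(C)=C(OC)C(C)(C)C(=O)CC(=O)OC(C)(C)C
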